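**Assumption:** the target SMILES has no stereocentre (Gardenin E is an achiral, planar flavone), so no enantiocontrol is needed. The only stereo-elements on the way are the racemic centres in 16 and 18 and the E-alkene in 17, and all three are erased before the target.

## Retrosynthetic overview
1. Gardenin E 22 ⇒ O-debenzylation and chelation-controlled 5-O-demethylation of 3',5'-bis(benzyloxy)-4',5,6,7,8-pentamethoxyflavone 19.
2. Pyrone ring C is the only ring built, and it is built last: 19 ⇒ oxidative cyclisation of 2'-hydroxychalcone 17.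
3. Key C–C bond (Cα=Cβ of 17) ⇒ intermolecular Claisen–Schmidt aldol condensation of acetophenone 10 with aldehyde 15.
4. Ring A piece 10 ⇐ 2,3,4-trimethoxybenzaldehyde 1 (Dakin, methylation, Vilsmeier, Dakin, Fries acylation).
5. Ring B piece 15 ⇐ methyl gallate 11 (4-O-methylation, 3,5-di-O-benzylation, reduction, oxidation).

## Route

**Step 1**
Reactants: 1 2,3,4-trimethoxybenzaldehyde
Product: 3 2,3,4-trimethoxyphenol, via aryl formate 2 (not isolated)
Conditions: 30% aq H2O2 (1.3 equiv), cat. conc. H2SO4, MeOH, rt, 16 h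
Reagents that add atoms: hydrogen peroxide, OO
Why: In this acid-catalysed Dakin (Baeyer–Villiger type) oxidation the aryl group, activated by o- and p-methoxy donors, migrates to oxygen and formate 2 is methanolysed in the same pot, with no stereocentre formed.

**Step 2**
Reactants: 3 2,3,4-trimethoxyphenol
Product: 4 1,2,3,4-tetramethoxybenzene
Conditions: MeI (1.5 equiv), K2CO3 (2 equiv), acetone, reflux, 6 h
Reagents that add atoms: iodomethane, CI
Why: This is a Williamson O-methylation (SN2) of the single phenoxide, and nothing else in the molecule can be alkylated.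

**Step 3**
Reactants: 4 1,2,3,4-tetramethoxybenzene
Product: 6 2,3,4,5-tetramethoxybenzaldehyde, via aryl iminium chloride 5 (not isolated)
Conditions: POCl3 (2 equiv), DMF, 0 → 80 °C, 4 h; then ice–water, 1 h
Reagents that add atoms: N,N-dimethylformamide, CN(C)C=O; water, O
Why: In this Vilsmeier–Haack formylation the two free positions of symmetric 4 are equivalent and each is ortho/para to methoxy groups, so one aldehyde forms and the iminium group blocks a second attack.

**Step 4**
Reactants: 6 2,3,4,5-tetramethoxybenzaldehyde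
Product: 8 2,3,4,5-tetramethoxyphenol, via aryl formate 7 (not isolated)
Conditions: 30% aq H2O2 (1.3 equiv), cat. conc. H2SO4, MeOH, rt, 16 h
Reagents that add atoms: hydrogen peroxide, OO
Why: This is the same acid-catalysed Dakin oxidation as in step 1, again favoured by the 2- and 4-methoxy donors, and the mild peroxide/MeOH medium does not take the phenol on to a quinone.

**Step 5**
Reactants: 8 2,3,4,5-tetramethoxyphenol
Product: 10 1-(2-hydroxy-3,4,5,6-tetramethoxyphenyl)ethan-1-one, via aryl acetate 9 (not isolated)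
Conditions: Ac2O (2 equiv), BF3·OEt2 (3 equiv), 80 °C, 3 h; then ice–water
Reagents that add atoms: acetic anhydride, CC(=O)OC(C)=O
Why: BF3-promoted O-acetylation followed by Fries rearrangement (Friedel–Crafts C-acylation) can only reach the one remaining ring C–H, which is ortho to the OH, and BF3 does not cleave aryl methyl ethers under these conditions.

**Step 6**
Reactants: 11 methyl gallate (methyl 3,4,5-trihydroxybenzoate)
Product: 12 methyl 3,5-dihydroxy-4-methoxybenzoate
Conditions: MeI (1.05 equiv), KHCO3 (1.2 equiv), DMF, N2, rt → 40 °C, 24 h; chromatography or recrystallisation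
Reagents that add atoms: iodomethane, CI
Why: This is a pKa-controlled Williamson methylation, because the 4-OH para to the ester is the most acidic and is the one deprotonated by bicarbonate, so limiting MeI alkylates it preferentially.

**Step 7**
Reactants: 12 methyl 3,5-dihydroxy-4-methoxybenzoate
Product: 13 methyl 3,5-bis(benzyloxy)-4-methoxybenzoate
Conditions: BnBr (2.4 equiv), K2CO3 (3 equiv), DMF, 60 °C, 6 h
Reagents that add atoms: benzyl bromide, BrCc1ccccc1
Why: Exhaustive Williamson benzylation caps both remaining phenols with groups that survive KOH, hydride and I2/DMSO and leave by hydrogenolysis at the end.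

**Step 8**
Reactants: 13 methyl 3,5-bis(benzyloxy)-4-methoxybenzoate
Product: 14 [3,5-bis(benzyloxy)-4-methoxyphenyl]methanol
Conditions: LiAlH4 (1 equiv), THF, 0 °C → rt, 2 h; quench Na2SO4·10H2O, filter
Reagents that add atoms: none
Why: Hydride reduction takes the ester to the primary alcohol while aryl benzyl and methyl ethers are inert to LiAlH4.

**Step 9**
Reactants: 14 [3,5-bis(benzyloxy)-4-methoxyphenyl]methanol
Product: 15 3,5-bis(benzyloxy)-4-methoxybenzaldehyde
Conditions: activated MnO2 (10 equiv), CH2Cl2, rt, 16 h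
Reagents that add atoms: none
Why: Heterogeneous MnO2 oxidation is selective for the benzylic alcohol, stops cleanly at the aldehyde and leaves the benzyl ethers untouched.

**Step 10 (key C–C bond formation)**
Reactants: 10 1-(2-hydroxy-3,4,5,6-tetramethoxyphenyl)ethan-1-one; 15 3,5-bis(benzyloxy)-4-methoxybenzaldehyde
Product: 17 (E)-3-[3,5-bis(benzyloxy)-4-methoxyphenyl]-1-(2-hydroxy-3,4,5,6-tetramethoxyphenyl)prop-2-en-1-one, via aldol adduct 16 (not isolated)
Conditions: KOH (50% aq, 10 equiv), EtOH–THF, rt, 36 h; then cold 1 M HCl to pH 3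
Reagents that add atoms: none
Why: In this Claisen–Schmidt crossed aldol condensation only 10 can enolise and only 15 is an aldehyde, and the racemic carbinol centre of 16 is lost by E1cB dehydration to the thermodynamically preferred E-enone.

**Step 11**
Reactants: 17 (E)-chalcone
Product: 19 3',5'-bis(benzyloxy)-4',5,6,7,8-pentamethoxyflavone, via flavanone 18 (not isolated)
Conditions: I2 (10 mol %), DMSO, 125 °C, 3 h; aq Na2S2O3 wash
Reagents that add atoms: none
Why: I2/DMSO oxidative cyclisation proceeds by oxa-Michael closure to racemic flavanone 18, α-iodination and HI loss, with DMSO re-oxidising HI, so the transient C2 centre is erased and acid never builds up enough to attack the ethers.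

**Step 12**
Reactants: 19 3',5'-bis(benzyloxy)-4',5,6,7,8-pentamethoxyflavone
Product: 21 3',5'-bis(benzyloxy)-5-hydroxy-4',6,7,8-tetramethoxyflavone, via aluminium chelate 20 (not isolated)
Conditions: anhydrous AlCl3 (3 equiv), MeCN, rt → 40 °C, TLC control (1–2 h); then 3% aq HCl, 60 °C, 30 min
Reagents that add atoms: none
Why: In this chelation-controlled Lewis-acid ether cleavage the MeCN-attenuated AlCl3 binds the C4 carbonyl and activates only the peri 5-OMe towards chloride, and any incidental benzyl loss is harmless because those groups are removed in step 13.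

**Step 13**
Reactants: 21 3',5'-bis(benzyloxy)-5-hydroxy-4',6,7,8-tetramethoxyflavone
Product: 22 Gardenin E (5,3',5'-trihydroxy-6,7,8,4'-tetramethoxyflavone)
Conditions: H2 (1 atm), 10% Pd/C, EtOAc–MeOH 1:1, rt, 4 h
Reagents that add atoms: none
Why: Catalytic hydrogenolysis cleaves both benzylic C–O bonds under neutral conditions that touch neither the methyl ethers nor the conjugated flavone C2=C3 bond, giving the achiral target.

## Compound list
1 | 2,3,4-trimethoxybenzaldehyde | COc1ccc(C=O)c(OC)c1OC | starting material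
2 | 2,3,4-trimethoxyphenyl formate (in situ) | COc1ccc(OC=O)c(OC)c1OC | intermediate
3 | 2,3,4-trimethoxyphenol | COc1ccc(O)c(OC)c1OC | intermediate
4 | 1,2,3,4-tetramethoxybenzene | COc1ccc(OC)c(OC)c1OC | intermediate
5 | N,N-dimethyl(2,3,4,5-tetramethoxybenzylidene)iminium chloride (in situ) | COc1cc(C=[N+](C)C)c(OC)c(OC)c1OC.[Cl-] | intermediate
6 | 2,3,4,5-tetramethoxybenzaldehyde | COc1cc(C=O)c(OC)c(OC)c1OC | intermediate
7 | 2,3,4,5-tetramethoxyphenyl formate (in situ) | COc1cc(OC=O)c(OC)c(OC)c1OC | intermediate
8 | 2,3,4,5-tetramethoxyphenol | COc1cc(O)c(OC)c(OC)c1OC | intermediate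
9 | 2,3,4,5-tetramethoxyphenyl acetate (in situ) | COc1cc(OC(C)=O)c(OC)c(OC)c1OC | intermediate
10 | 1-(2-hydroxy-3,4,5,6-tetramethoxyphenyl)ethan-1-one | CC(=O)c1c(O)c(OC)c(OC)c(OC)c1OC | intermediate
11 | methyl gallate | COC(=O)c1cc(O)c(O)c(O)c1 | starting material
12 | methyl 3,5-dihydroxy-4-methoxybenzoate | COC(=O)c1cc(O)c(OC)c(O)c1 | intermediate
13 | methyl 3,5-bis(benzyloxy)-4-methoxybenzoate | COC(=O)c1cc(OCc2ccccc2)c(OC)c(OCc2ccccc2)c1 | intermediate
14 | [3,5-bis(benzyloxy)-4-methoxyphenyl]methanol | OCc1cc(OCc2ccccc2)c(OC)c(OCc2ccccc2)c1 | intermediate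
15 | 3,5-bis(benzyloxy)-4-methoxybenzaldehyde | O=Cc1cc(OCc2ccccc2)c(OC)c(OCc2ccccc2)c1 | intermediate
16 | racemic 3-[3,5-bis(benzyloxy)-4-methoxyphenyl]-3-hydroxy-1-(2-hydroxy-3,4,5,6-tetramethoxyphenyl)propan-1-one (in situ) | COc1c(OCc2ccccc2)cc(C(O)CC(=O)c2c(O)c(OC)c(OC)c(OC)c2OC)cc1OCc1ccccc1 | intermediate
17 | (E)-3-[3,5-bis(benzyloxy)-4-methoxyphenyl]-1-(2-hydroxy-3,4,5,6-tetramethoxyphenyl)prop-2-en-1-one | COc1c(OCc2ccccc2)cc(/C=C/C(=O)c2c(O)c(OC)c(OC)c(OC)c2OC)cc1OCc1ccccc1 | intermediate
18 | racemic 3',5'-bis(benzyloxy)-4',5,6,7,8-pentamethoxyflavanone (in situ) | COc1c(OCc2ccccc2)cc(C2CC(=O)c3c(OC)c(OC)c(OC)c(OC)c3O2)cc1OCc1ccccc1 | intermediate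
19 | 3',5'-bis(benzyloxy)-4',5,6,7,8-pentamethoxyflavone | COc1c(OCc2ccccc2)cc(-c2cc(=O)c3c(OC)c(OC)c(OC)c(OC)c3o2)cc1OCc1ccccc1 | intermediate
20 | 5-O-dichloroaluminium chelate of 21 (in situ) | COc1c(OCc2ccccc2)cc(-c2cc(=O)c3c(O[Al](Cl)Cl)c(OC)c(OC)c(OC)c3o2)cc1OCc1ccccc1 | intermediate
21 | 3',5'-bis(benzyloxy)-5-hydroxy-4',6,7,8-tetramethoxyflavone | COc1c(OCc2ccccc2)cc(-c2cc(=O)c3c(O)c(OC)c(OC)c(OC)c3o2)cc1OCc1ccccc1 | intermediate
22 | Gardenin E | COc1c(O)cc(-c2cc(=O)c3c(O)c(OC)c(OC)c(OC)c3o2)cc1O | target

## Summary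
**Total step count:** 13.
**Longest linear sequence:** 9 steps (1–5, then 10–13). The ring B branch (steps 6–9) runs in parallel.

## Three steps most likely to fail, with fallbacks

**Step 6 (mono-methylation of one of three phenols; over-alkylation or 3-O-methylation).**
- The fallback sets out from 11 and comes back at 12.
- Peracetylate 11 (Ac2O, pyridine) to methyl 3,4,5-triacetoxybenzoate F1.
- Heat F1 with MeI and K2CO3 in refluxing acetone. Only the 4-acetate is cleaved, because its phenoxide is the best leaving group (para to the ester). That phenoxide is methylated in situ to methyl 3,5-diacetoxy-4-methoxybenzoate F2.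
- Methanolyse the two remaining acetates (cat. HCl, MeOH) to obtain 12.
- Selectivity then rests on differential ester lability rather than on competing phenoxide alkylation.

**Step 11 (oxidative cyclisation; ether loss by HI or incomplete dehydrogenation at 125 °C).**
- The fallback sets out from 10 and 13 and comes back at 19.
- Treat 10 with LiHMDS (3.5 equiv, THF, −78 °C) and add ester 13 (→ rt). This intermolecular crossed Claisen condensation gives 1-[3,5-bis(benzyloxy)-4-methoxyphenyl]-3-(2-hydroxy-3,4,5,6-tetramethoxyphenyl)propane-1,3-dione F3.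
- F3 already has the flavone oxidation level. It closes to 19 by simple cyclodehydration (cat. p-TsOH, toluene, reflux), so no oxidant is needed.

**Step 12 (selective 5-O-demethylation; risk of also cleaving the 6-OMe or the flanked 4'-OMe with a Lewis acid).**
- The fallback sets out from 19 and comes back at 22.
- Hydrogenolyse first (H2, Pd/C, EtOAc–MeOH) to 3',5'-dihydroxy-4',5,6,7,8-pentamethoxyflavone F4.
- Reflux F4 in 3 M HCl in aqueous EtOH (24–40 h). This Brønsted-acid medium cleaves only the methoxy group peri to the protonated carbonyl.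
- No metal is present to chelate the B-ring hydroxyls, so the 4'-OMe is left intact and 22 is obtained directly.

## Further compounds
F1 | step 6 | methyl 3,4,5-triacetoxybenzoate | COC(=O)c1cc(OC(C)=O)c(OC(C)=O)c(OC(C)=O)c1
F2 | step 6 | methyl 3,5-diacetoxy-4-methoxybenzoate | COC(=O)c1cc(OC(C)=O)c(OC)c(OC(C)=O)c1
F3 | step 11 | 1-[3,5-bis(benzyloxy)-4-methoxyphenyl]-3-(2-hydroxy-3,4,5,6-tetramethoxyphenyl)propane-1,3-dione | COc1c(OCc2ccccc2)cc(C(=O)CC(=O)c2c(O)c(OC)c(OC)c(OC)c2OC)cc1OCc1ccccc1
F4 | step 12 | 3',5'-dihydroxy-4',5,6,7,8-pentamethoxyflavone | COc1c(O)cc(-c2cc(=O)c3c(OC)c(OC)c(OC)c(OC)c3o2)cc1O
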